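**Plan**
- The retrosynthesis cuts ring C at two bonds on neighbouring ring A carbons, C4(=O)–C4a and O1–C8a. This leaves 3,4,5-trimethoxybenzyne and an open-chain (S)-β-hydroxy acyl unit (O1–C2–C3–C4 carrying ring B).
- Enabling feature: ring A carries O1 (on C8a), the acyl carbon (on C4a) and a methoxy group (on C5) on three consecutive carbons. A 3-alkoxyaryne delivers this pattern, taking the nucleophile at the carbon remote from OMe and the electrophile at the carbon beside OMe.
- Forward: rings A and B are bought. The aryne precursor comes in two steps from symmetric 3,4,5-trimethoxyphenol and the chain in two steps from a β-keto ester. Ring C arises last in one flask, O1–C8a first and C4–C4a as the ring-closing bond.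
- Helpers: iodide and triflate trigger the aryne. A Weinreb amide holds the carbonyl as a lithium hemiaminal until the acid quench, so the base-labile flavanone never meets base. All three leave in the key step itself.
- Stereochemistry: C2 is set by Noyori–Ikariya asymmetric transfer hydrogenation of the aryl ketone and is carried unchanged, because the C2–O bond is never broken.

Key step: step 5

Assumption: compounds 1 and 4 are taken as catalogue chemicals, and flavanone numbering (O1, C2, C3, C4, C4a, C5 to C8, C8a) is used for the atoms of rings A and C throughout.

**Step 1**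
Reactants: 1 3,4,5-trimethoxyphenol
Product: 2 2-iodo-3,4,5-trimethoxyphenol
Conditions: NIS (1.0 equiv), MeCN, −20 to 0 °C, dark
Reagents that add atoms: N-iodosuccinimide, O=C1CCC(=O)N1I
Why: Electrophilic aromatic iodination of a strongly activated phenol, in which the only two free ring positions are equivalent by symmetry and lie ortho to OH and ortho/para to methoxy groups, so one equivalent of NIS at low temperature should give the single mono-iodide.

**Step 2**
Reactants: 2 2-iodo-3,4,5-trimethoxyphenol
Product: 3 2-iodo-3,4,5-trimethoxyphenyl trifluoromethanesulfonate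
Conditions: Tf2O, pyridine, CH2Cl2, 0 °C
Reagents that add atoms: trifluoromethanesulfonic anhydride, O=S(=O)(OS(=O)(=O)C(F)(F)F)C(F)(F)F
Why: Standard O-triflation of a phenol, which places the leaving group ortho to iodine as aryne generation requires and leaves the aryl iodide and the methyl ethers untouched.

**Step 3**
Reactants: 4 ethyl 3-(3,4-dimethoxyphenyl)-3-oxopropanoate
Product: 5 ethyl (S)-3-(3,4-dimethoxyphenyl)-3-hydroxypropanoate
Conditions: RuCl[(S,S)-TsDPEN](p-cymene) (1 mol %), HCO2H/Et3N (5:2), 35 °C
Reagents that add atoms: none
Why: Noyori–Ikariya asymmetric transfer hydrogenation of an aryl ketone, in whose outer-sphere six-membered transition state the aryl ring lies under the p-cymene ligand (CH/π contact), so the (S,S)-catalyst should deliver hydride to the Re face and set the (S)-benzylic carbinol (later C2) while the ester stays inert.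

**Step 4**
Reactants: 5 ethyl (S)-3-(3,4-dimethoxyphenyl)-3-hydroxypropanoate
Product: 6 (S)-3-(3,4-dimethoxyphenyl)-3-hydroxy-N-methoxy-N-methylpropanamide
Conditions: MeNHOMe·HCl, i-PrMgCl, THF, −20 to 0 °C; aq NH4Cl
Reagents that add atoms: N,O-dimethylhydroxylamine hydrochloride, CNOC.Cl
Why: Weinreb amide formation by aminolysis of the ester with the chloromagnesium amide made in situ, during which the hydroxyl is held as a magnesium alkoxide that cannot leave, so dehydration and retro-aldol cleavage should stay slow at this temperature and the stereocentre is untouched.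

**Step 5**
Reactants: 6 (S)-3-(3,4-dimethoxyphenyl)-3-hydroxy-N-methoxy-N-methylpropanamide; 3 2-iodo-3,4,5-trimethoxyphenyl trifluoromethanesulfonate
Product: 12 (2S)-5,6,7,3',4'-pentamethoxyflavanone, via lithium alkoxide 7 (not isolated), via 2-lithioaryl triflate 8 (not isolated), via 3,4,5-trimethoxybenzyne 9 (not isolated), via aryllithium adduct 10 (not isolated), via lithium hemiaminal 11 (not isolated)
Conditions: 6, n-BuLi (1.0 equiv), THF, −78 °C; 3 (1.3 equiv); n-BuLi (1.25 equiv) dropwise, −78 °C; AcOH/THF, −78 °C to rt
Reagents that add atoms: none
Why: Proposed new method: iodine–lithium exchange on 3 gives 8, which loses LiOTf at −78 °C to give aryne 9; the proton-free lithium alkoxide 7 adds through oxygen, and the resulting aryllithium 10 attacks its own Weinreb amide to give the chelated hemiaminal 11, which releases the ketone only in the acid quench. The closest known reaction types are the annulation of arynes with salicylate esters to xanthones, the insertion of arynes into the N–C(O) bond of β-lactams, Parham cycliacylation on Weinreb amides and the n-BuLi generation of 3-alkoxybenzynes from 2-iodoaryl triflates; the new element is an aliphatic, enolisable β-hydroxy acyl donor as the O/C(=O) partner. Ring C closes in the 6-exo-trig mode by formation of the C4–C4a bond directly after the O1–C8a bond. No new stereocentre survives (C4 of 11 is lost on collapse), and C2 keeps its S configuration because its C–O bond is never broken and the ranking O > aryl > CH2 > H is the same before and after. The regioselectivity needed is oxygen at the aryne carbon remote from the flanking methoxy group and the carbanion beside it; that methoxy group (later C5-OMe) secures this by distorting the aryne so that the remote carbon is the more linear and more electrophilic one, and by stabilising the lithiated carbon between two oxygen-bearing carbons. Acylation must also outrun proton transfer and base-induced opening of the flavanone, which is secured by removing the only acidic OH as butane beforehand, by coordination of lithium to the amide carbonyl in 10, and by 11 keeping the carbonyl masked until AcOH is added.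

**Compound list**
1 | 3,4,5-trimethoxyphenol | COc1cc(O)cc(OC)c1OC | starting material
2 | 2-iodo-3,4,5-trimethoxyphenol | COc1cc(O)c(I)c(OC)c1OC | intermediate
3 | 2-iodo-3,4,5-trimethoxyphenyl trifluoromethanesulfonate | COc1cc(OS(=O)(=O)C(F)(F)F)c(I)c(OC)c1OC | intermediate
4 | ethyl 3-(3,4-dimethoxyphenyl)-3-oxopropanoate | CCOC(=O)CC(=O)c1ccc(OC)c(OC)c1 | starting material
5 | ethyl (S)-3-(3,4-dimethoxyphenyl)-3-hydroxypropanoate | COc1ccc([C@H](CC(=O)OCC)O)cc1OC | intermediate
6 | (S)-3-(3,4-dimethoxyphenyl)-3-hydroxy-N-methoxy-N-methylpropanamide | COc1ccc([C@H](CC(=O)N(C)OC)O)cc1OC | intermediate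
7 | lithium (S)-alkoxide of 6 | COc1ccc([C@H](CC(=O)N(C)OC)O[Li])cc1OC | intermediate
8 | 2-lithio-3,4,5-trimethoxyphenyl trifluoromethanesulfonate | COc1cc(OS(=O)(=O)C(F)(F)F)c([Li])c(OC)c1OC | intermediate
9 | 3,4,5-trimethoxybenzyne (1,2-didehydro-3,4,5-trimethoxybenzene) | COC1=C(OC)C(OC)=CC#C1 | intermediate
10 | (S)-3-(3,4-dimethoxyphenyl)-3-(2-lithio-3,4,5-trimethoxyphenoxy)-N-methoxy-N-methylpropanamide | COc1ccc([C@H](CC(=O)N(C)OC)Oc2c([Li])c(OC)c(OC)c(OC)c2)cc1OC | intermediate
11 | lithium (2S)-2-(3,4-dimethoxyphenyl)-5,6,7-trimethoxy-4-[methoxy(methyl)amino]chroman-4-olate (C4 undefined, transient) | COc1ccc([C@@H]2CC(O[Li])(N(C)OC)c3c(cc(OC)c(OC)c3OC)O2)cc1OC | intermediate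
12 | (2S)-5,6,7,3',4'-pentamethoxyflavanone | COc1ccc([C@@H]2CC(=O)c3c(cc(OC)c(OC)c3OC)O2)cc1OC | target

**Step count**
Total steps: 5 (convergent). Longest linear sequence: 3 steps (4 → 5 → 6 → 12, or 1 → 2 → 3 → 12).

**Steps most likely to fail**

1. Step 5 (proposed new method).
 - Risk: capture of the aryne by the aggregated lithium alkoxide may be slower than consumption of the aryne by n-BuLi or by its lithiated precursor. In the adduct, proton transfer from C3–H to the aryl carbanion, followed by loss of the aryloxide, may compete with acylation.
 - Fallback (known chemistry): the two bonds are made in separate operations, with the ether formed at the alkyl carbon instead of the aryl carbon. It sets out from 4 and 2.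
 - Transfer hydrogenation of 4 with the enantiomeric catalyst RuCl[(R,R)-TsDPEN](p-cymene) should give ethyl (R)-3-(3,4-dimethoxyphenyl)-3-hydroxypropanoate F1.
 - Aminolysis as in step 4 should give (R)-3-(3,4-dimethoxyphenyl)-3-hydroxy-N-methoxy-N-methylpropanamide F2.
 - Mitsunobu etherification of F2 with iodophenol 2 (PPh3, DIAD, toluene, 0 °C) should invert the carbinol carbon. The product is (S)-3-(3,4-dimethoxyphenyl)-3-(2-iodo-3,4,5-trimethoxyphenoxy)-N-methoxy-N-methylpropanamide F3.
 - Iodine–lithium exchange on F3 (n-BuLi, THF, −78 °C, Parham cycliacylation) generates aryllithium 10. The route is rejoined there and runs on through 11 to 12.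

2. Step 1.
 - Risk: double iodination, and oxidative demethylation of the very electron-rich free phenol towards a quinone.
 - Fallback: the order of events is reversed, so that the ring meets the iodinating agent only after the phenol is masked as the electron-withdrawing sulfonate it needs anyway. It sets out from 1.
 - Tf2O and pyridine in CH2Cl2 at 0 °C should give 3,4,5-trimethoxyphenyl trifluoromethanesulfonate F4.
 - The two free positions of F4 are again equivalent. NIS with catalytic CF3CO2H in MeCN at room temperature should iodinate one of them, and the route is rejoined at 3.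

3. Step 4.
 - Risk: base-induced dehydration (E1cB) to the cinnamamide, or retro-aldol cleavage with erosion of configuration, under the strongly basic magnesium amide.
 - Fallback: the metal amide is avoided by going through the free acid and a near-neutral coupling. It sets out from 5.
 - LiOH in THF/H2O at 0 °C, then mild acidification, should give (S)-3-(3,4-dimethoxyphenyl)-3-hydroxypropanoic acid F5.
 - F5 is coupled with MeNHOMe·HCl using EDC·HCl, HOBt and N-methylmorpholine in CH2Cl2, and the route is rejoined at 6.

**Further compounds**
F1 | step 5 | ethyl (R)-3-(3,4-dimethoxyphenyl)-3-hydroxypropanoate | COc1ccc([C@@H](CC(=O)OCC)O)cc1OC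
F2 | step 5 | (R)-3-(3,4-dimethoxyphenyl)-3-hydroxy-N-methoxy-N-methylpropanamide | COc1ccc([C@@H](CC(=O)N(C)OC)O)cc1OC
F3 | step 5 | (S)-3-(3,4-dimethoxyphenyl)-3-(2-iodo-3,4,5-trimethoxyphenoxy)-N-methoxy-N-methylpropanamide | COc1ccc([C@H](CC(=O)N(C)OC)Oc2c(I)c(OC)c(OC)c(OC)c2)cc1OC
F4 | step 1 | 3,4,5-trimethoxyphenyl trifluoromethanesulfonate | COc1cc(OS(=O)(=O)C(F)(F)F)cc(OC)c1OC
F5 | step 4 | (S)-3-(3,4-dimethoxyphenyl)-3-hydroxypropanoic acid | COc1ccc([C@H](CC(=O)O)O)cc1OC
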